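The pitfall in a share taken early is that its scatter can pass for chemistry. These are the flasks, what was read, and what was asked.

| setting | Tuesday's | Thursday's | flask |
|---|---|---|---|
| Q | 0.80 M | 0.80 M | 0.80 M |
| L | 1 equiv | 1 equiv | 1.00 equiv |
| X | 2 mol% | 1.3 mol% | 2 mol% |
| remark | the very flask that is asked about, followed so far | run made earlier |  |
| time |  |  | 25 h |

| run | time / h | J / % | Z / % |
|---|---|---|---|
| Tuesday's | 0.167 | 18.2 | 10.2 |
| Tuesday's | 0.500 | 37.0 | 24.7 |
| Tuesday's | 0.833 | 47.1 | 29.7 |
| Tuesday's | 1.33 | 56.0 | 32.8 |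
| Tuesday's | 2.00 | 58.8 | 35.4 |
| Tuesday's | 2.50 | 60.5 | 38.6 |
| Tuesday's | 3.00 | 61.2 | 37.6 |
| Thursday's | 1.00 | 43.9 | 27.8 |
| Thursday's | 2.50 | 58.9 | 33.7 |
| Thursday's | 5.00 | 58.7 | 36.9 |
| Thursday's | 8.00 | 63.0 | 37.6 |
| Thursday's | 10.0 | 61.1 | 35.2 |
| Thursday's | 15.0 | 61.3 | 36.2 |
| Thursday's | 20.0 | 62.0 | 38.1 |

(readings scatter by 1 percentage point)

- the numbers in the tables scatter by 1 percentage point (one standard deviation)

- share of J in J plus Z at 15 s
- share of J in J plus Z at 20 min
- share of J in J plus Z at 25 h
- which of J and Z there is more of at 25 h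

1. I carried one quantity, the branch share s (the selectivity for J): J divided by J plus Z in the last reading of Tuesday's run, 61.9%.
2. Two numbers in Tuesday's run seemed not to go together. At 0.167 h the share was 64.1%, but at 3.00 h it was 61.9%, so J appeared to be losing ground by 2.1 percentage points.
3. The first reading held J plus Z of just 28.4% of the charge, and I reckoned that the scatter of each yield moved its share by 2.6 points. The gap is smaller than that, so I read no drift in Tuesday's run.
4. Thursday's run, with 1.3 mol% of X, gave 61.9% at 20.0 h, level with s.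
5. I therefore held s at 15 s, 20 min and 25 h, with more J than Z.
6. The forecast said 62%, 62% and 62%, with J ahead. Its ground: “The constant ratio from the start points to parallel formation of J and Z, with no detectable interconversion.”
7. The flask gave 62.3%, 62.3% and 62.3%, with J ahead, 62.3% against 37.7% for Z.

    Q ⇌ L, settled at all times (K = 0.930)
    Q + X → X + Z (k = 90.0 M⁻¹ h⁻¹)
    X + L → X + J (k = 160 M⁻¹ h⁻¹)
    X → G (k = 0.110 h⁻¹)
    2 X → E (k = 5.90 M⁻¹ h⁻¹)

The neighbouring flask was the same flask with 1.2 mol% of X in place of 2 mol%. I applied the same reckoning and carried s, 61.9%, unchanged to its three times. Its share came out at 62.3% at 15 s, 62.3% at 20 min and 62.3% at 25 h. At 25.0 h, X in the neighbouring flask stood at 3.26% of the catalyst charged, and that flask still held 0.087% of its charged Q and 0.081% of its charged L.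

(The runs were generated by integration from invented constants; noise was put on by code.)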